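Numbers refer to the compound list after the steps. Two abbreviations are used in names: ArA = 2,4-bis(benzyloxy)-6-(methoxymethoxy)phenyl and ArC = 2,4,6-tris(benzyloxy)phenyl.

## Analysis of the target

The target is a meta-terphenyl made of three phloroglucinol rings. The central ring B carries ring A at B1 and ring C at B5, hydroxyls at B2, B4 and B6, and its only hydrogen at B3. Each terminal ring is attached through the carbon that lies between two of its oxygens. Of the nine phenolic oxygens one, an ortho oxygen of ring A, is a hydrogen sulfate ester. There is no stereocentre; the A–B axis has four ortho oxygens and an unsymmetrical ring A and could be a stereogenic axis, but none is specified. The sensitive groups are the aryl sulfate monoester, which acid cleaves and which is therefore made late and kept as a salt, and the three electron-rich rings, whose free CH positions react with electrophiles and oxidants. The synthesis is hard for two reasons: both biaryl bonds are tetra-ortho-oxygenated and join very electron-rich rings, and one oxygen out of nine, nearly identical to three others, must be singled out for sulfation. The strategy rests on ring B: B2, B1, B6 and B5 carry O, aryl, O, aryl on four consecutive carbons, the pattern of a 2,4-dioxygenated 3,5-diarylcyclopentadienone. The remaining atoms B4 (C–OH) and B3 (C–H) are the two carbons of a ketene acetal.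

## Retrosynthetic reasoning

**29 back to 25.** The sulfate S–O bond and the eight benzyl C–O bonds are cut first, which leads through salt 27 and phenol 26 to the fully protected terphenyl 25. Sulfation needs one free phenol and eight masked ones, so the oxygen to be sulfated is carried as an acetal (methoxymethyl) ether that is removed without touching benzyl ethers. The forward steps have to free that one oxygen, sulfate it, and then remove all benzyl groups under neutral conditions that leave the sulfate monoester intact.

**25 back to 24.** The benzyl–oxygen bond at B4 is cut. This oxygen is the one the ring synthesis delivers as a free phenol, and it is capped so that ring A holds the only free hydroxyl at the sulfation stage.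

**24 back to 17 and 20 (key disconnection).** Ring B is opened at B2–B3 and B4–B5, and a one-carbon carbonyl bridge is put back between B2 and B5. This leaves dienone 17 and ketene acetal 20. Cutting here removes both hindered biaryl bonds from the list of bonds to be made: in 17 they are ordinary bonds from an aryl ring to a ring carbon. The forward reaction must add the acetal carbon of 20 to the aryl-bearing diene terminus and the methylene to the benzyloxy-bearing terminus, expel the carbonyl bridge, and aromatise.

**17 back to 15.** The C2=C3 double bond of the dienone is cut as an intramolecular aldol condensation of ene-dione 15, the ring closure used for tetraarylcyclopentadienones. A shorter-looking path, etherifying twice a ring-closed triketone from a double Claisen condensation, is not taken. Such a ring enolises so as to keep the carbonyl between the two aryl-bearing carbons, where it is conjugated with both enol ethers. The bis-ether formed would have aryl groups on both diene termini and would lead to a catechol-type ring B. 17 is the isomer that this preference avoids, so its central benzyloxy group is installed before the ring exists.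

**15 back to 14, and 14 back to 12 and 6.** The enol ether O–benzyl bond is cut, giving triketone 14. In 14 the enolisable carbon lies between a carbonyl that is part of a 1,2-dione and an ordinary ketone; the enolate charge sits on the former, which is the oxygen that must be benzylated. The C–C bond between the 1,2-dione and the aryl-bearing carbon is then cut as a crossed Claisen condensation of ketone 12 with the non-enolisable keto ester 6.

**12 back to 7 and 9.** The ketone comes from alcohol 11, and the aryl–CH2 bond is cut to an aryl anion (10, from bromide 8, from 7) and epoxide 9. The benzyloxy group that becomes the B2 oxygen is already in 9.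

**6 back to 1 and 2.** The aryl–acyl bond and the ester are traced to benzofurandione 4, formed from phenol 1 and 2. Ring closure through the phenol oxygen fixes the acyl group next to that oxygen, and the same oxygen then receives the acetal protecting group, so the sulfation site is defined in the first step.

**20 back to 18.** The second silyl group is cut from the enolate oxygen of silyl ester 18.

## Alternatives that were turned down

**Alternative 1:** oxidative trimerisation. Both biaryl bonds are cut at once. In the forward step three molecules of 1,3,5-trimethoxybenzene A1 are joined by a one-electron or hypervalent-iodine oxidant to 1,3,5-trimethoxy-2,4-bis(2,4,6-trimethoxyphenyl)benzene A2.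
- For it: the whole carbon skeleton comes in one step from a cheap arene, and regiochemistry is no issue because every coupling site is between two methoxy groups.
- Against it: chain length is not controlled, since the biaryl and the terphenyl are each more easily oxidised than A1, so dimer and higher oligomers accompany A2.
- Decisive: A2 has nine identical methyl ethers. Their removal gives the nonaphenol 2,4-bis(2,4,6-trihydroxyphenyl)benzene-1,3,5-triol A3, in which the four ortho hydroxyls of the terminal rings are equivalent and barely differ from the other five. Mono-sulfation would be statistical, and removing nine methyl ethers needs Lewis acids that a sulfate would not survive.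
- Comparison: on step economy for the skeleton this alternative is clearly stronger. The chosen route pays in length for carrying the sulfation site under its own protecting group from step 1 to 25, and it makes no biaryl bond by coupling.

**Alternative 2:** sulfate-bridged intramolecular oxidative coupling. The A–B bond is cut with the sulfur already in place. Bis[3,5-bis(benzyloxy)phenyl] sulfate A4 is oxidised at high dilution so that the two carbons ortho to the sulfate oxygens join, giving the seven-membered cyclic sulfate 4,4',6,6'-tetrakis(benzyloxy)biphenyl-2,2'-diyl sulfate A5.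
- For it: the sulfur is introduced on a simple phenol, the tether enforces ortho,ortho' coupling, and because A5 is symmetrical, opening either S–O bond gives the same biaryl monosulfate with the sulfate on the right kind of oxygen.
- Against it: the sulfate oxygen is electron-withdrawing and deactivates the positions that must couple, while the positions between two benzyloxy groups stay more electron-rich and favour intermolecular coupling.
- Against it: ring C is still missing. It would have to be attached between two oxygens of one ring of A5 by a second tetra-ortho-substituted biaryl coupling, with four similar CH positions on two rings that are identical in A5, and with a sulfate ester present.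
- Comparison: on the sulfation problem this alternative is as strong or stronger, since the site is fixed by construction. On the skeleton it is weaker: it delivers one of the two biaryl bonds, whereas dienone 17 already holds both aryl–ring bonds before ring B is formed.

**Alternative 3:** aryne capture with Truce–Smiles aryl transfer. The A–B bond and one C–O bond are cut. The aryne released by fluoride from 3,5-bis(benzyloxy)-2-(trimethylsilyl)phenyl trifluoromethanesulfonate A6 is attacked by a sulfonate oxygen of caesium 2,4,6-tris(benzyloxy)benzenesulfonate A7. The aryl anion formed then attacks the sulfonyl-bearing carbon, the sulfonyl group is lost, and 2',4,4',6,6'-pentakis(benzyloxy)biphenyl-2-ol A8 results.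
- For it: A8 has exactly one free hydroxyl, on the ortho oxygen of ring A, so the reaction itself marks the sulfation site; the hindered biaryl bond forms without a transition metal.
- Against it: a sulfonate oxygen is a weak nucleophile towards an aryne, and the ipso attack of a Truce–Smiles step needs an electron-poor migrating ring, whereas here the ring carries three alkoxy groups. Proton capture by the aryl anion is the likely outcome.
- Against it: ring C is again missing and would have to be coupled onto the tris(benzyloxy) ring of A8 in competition with the more reactive phenol ring.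
- Comparison: this alternative is stronger on marking the sulfation site and shorter to the first biaryl bond. The chosen route offers a well-precedented ring-forming reaction that delivers the complete terphenyl with all nine oxygens placed.

Key step: step 10

Assumption: the target SMILES has no stereo descriptor, so the hindered A–B axis is left unassigned and the product is racemic with respect to it.
Assumption: 1, 7 and 9 are taken as catalogue compounds (1 and 7 are the di- and tribenzyl ethers of phloroglucinol), as are 2 and 18.

## Route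

Step 1
Reactants: 1 3,5-bis(benzyloxy)phenol; 2 oxalyl chloride
Product: 4 4,6-bis(benzyloxy)-1-benzofuran-2,3-dione, via aryl chlorooxalate 3 (not isolated)
Conditions: (COCl)2 (1.3 equiv), CH2Cl2, 0 °C to reflux
Reagents that add atoms: none
Why: O-acylation gives 3, whose acid chloride closes onto the ortho carbon, activated by the para benzyloxy group (intramolecular Friedel–Crafts acylation, the usual route from electron-rich phenols to benzofuran-2,3-diones); closure through the phenol oxygen fixes the acyl group next to the oxygen that will be sulfated.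

Step 2
Reactants: 4 4,6-bis(benzyloxy)-1-benzofuran-2,3-dione
Product: 6 methyl 2-[2,4-bis(benzyloxy)-6-(methoxymethoxy)phenyl]-2-oxoacetate, via sodium phenoxide 5 (not isolated)
Conditions: NaOMe (1.05 equiv), MeOH/THF, 0 °C; evaporate; MOMCl (1.3 equiv), DMF, 0 °C to rt
Reagents that add atoms: sodium methoxide, C[O-].[Na+]; chloromethyl methyl ether, COCCl
Why: Methoxide opens the aryl ester (transesterification) to phenoxide 5, which is far less basic than methoxide and so does not re-close; Williamson-type O-alkylation then installs the acetal ether that marks the sulfation site.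

Step 3
Reactants: 7 1,3,5-tris(benzyloxy)benzene
Product: 8 2-bromo-1,3,5-tris(benzyloxy)benzene
Conditions: NBS (1.0 equiv), CH2Cl2, −78 to 0 °C
Reagents that add atoms: N-bromosuccinimide, O=C1CCC(=O)N1Br
Why: Electrophilic aromatic bromination; the three CH positions of 7 are equivalent, and one equivalent at low temperature should stop at the monobromide because bromine deactivates the ring.

Step 4
Reactants: 8 2-bromo-1,3,5-tris(benzyloxy)benzene; 9 2-[(benzyloxy)methyl]oxirane (racemic)
Product: 11 1-(benzyloxy)-3-[2,4,6-tris(benzyloxy)phenyl]propan-2-ol (racemic), via aryllithium 10 (not isolated)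
Conditions: n-BuLi (1.05 equiv), THF, −78 °C; then 9 (1.2 equiv), BF3·OEt2 (1.2 equiv), −78 °C; aq. NaHCO3
Reagents that add atoms: none
Why: Bromine–lithium exchange is fast at −78 °C and avoids benzylic deprotonation; the Lewis-acid-assisted opening of the terminal epoxide occurs at the unsubstituted carbon and makes the hindered aryl–CH2 bond; the carbinol centre is racemic and is removed in step 5.

Step 5
Reactants: 11 1-(benzyloxy)-3-[2,4,6-tris(benzyloxy)phenyl]propan-2-ol
Product: 12 1-(benzyloxy)-3-[2,4,6-tris(benzyloxy)phenyl]propan-2-one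
Conditions: Dess–Martin periodinane (1.3 equiv), CH2Cl2, 0 °C to rt
Reagents that add atoms: none
Why: Dess–Martin oxidation of a secondary alcohol; the reagent is not electrophilic enough to attack the electron-rich arene.

Step 6
Reactants: 12 1-(benzyloxy)-3-[2,4,6-tris(benzyloxy)phenyl]propan-2-one; 6 methyl 2-[2,4-bis(benzyloxy)-6-(methoxymethoxy)phenyl]-2-oxoacetate
Product: 14 5-(benzyloxy)-1-(ArA)-3-(ArC)pentane-1,2,4-trione, via potassium enolate 13 (not isolated)
Conditions: KOt-Bu (2.2 equiv), THF, −20 to 0 °C; then AcOH
Reagents that add atoms: none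
Why: Crossed Claisen condensation of a ketone enolate with a non-enolisable keto ester under equilibrating conditions; the benzylic α-position is the more acidic one, addition to the shielded keto group of 6 is reversible, and deprotonation of the 2-aryl-1,3-diketone drives acylation at the ester and keeps the CH2OBn group from enolising.

Step 7
Reactants: 14 5-(benzyloxy)-1-(ArA)-3-(ArC)pentane-1,2,4-trione
Product: 15 (2E)-2,5-bis(benzyloxy)-1-(ArA)-3-(ArC)pent-2-ene-1,4-dione
Conditions: BnBr (1.2 equiv), Cs2CO3 (1.5 equiv), DMF, 0 °C to rt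
Reagents that add atoms: benzyl bromide, BrCc1ccccc1
Why: O-alkylation of a β-diketonate: the central carbon is blocked by ring C, and the charge should sit on the oxygen of the carbonyl that belongs to the 1,2-dione (the more electron-poor one), as in the O-alkylation of acylpyruvate enolates; the (2E) isomer keeps the aroyl group away from ring C and is the one that can cyclise.

Step 8
Reactants: 15 (2E)-2,5-bis(benzyloxy)-1-(ArA)-3-(ArC)pent-2-ene-1,4-dione
Product: 17 2,4-bis(benzyloxy)-3-(ArA)-5-(ArC)cyclopenta-2,4-dien-1-one, via aldol 16 (not isolated)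
Conditions: KOt-Bu (0.3 equiv), t-BuOH/THF, 4 Å molecular sieves, 0 °C to rt
Reagents that add atoms: none
Why: Intramolecular aldol condensation, the ring-closing stage of the classical cyclopentadienone synthesis from a 1,2-diketone and a ketone: the only enolisable carbon (CH2OBn) adds to the aryl ketone in a five-membered closure and E1cB dehydration of 16 gives the dienone; any (2Z) isomer of 15 should equilibrate by reversible alkoxide addition, and the product has no acidic hydrogen left.

Step 9
Reactants: 18 trimethylsilyl acetate
Product: 20 1,1-bis(trimethylsilyloxy)ethene, via lithium enolate 19 (not isolated)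
Conditions: LiN(i-Pr)2 (1.05 equiv), THF, −78 °C; Me3SiCl (1.2 equiv), −78 °C to rt; distil
Reagents that add atoms: chlorotrimethylsilane, C[Si](C)(C)Cl
Why: Deprotonation of the silyl ester and O-silylation of its enolate, the standard preparation of bis(silyl) ketene acetals.

Step 10
Reactants: 17 2,4-bis(benzyloxy)-3-(ArA)-5-(ArC)cyclopenta-2,4-dien-1-one; 20 1,1-bis(trimethylsilyloxy)ethene
Product: 24 3,5-bis(benzyloxy)-4-(ArA)-2-(ArC)phenol, via bridged ketone 21 (not isolated), via cyclohexadiene 22 (not isolated), via aryl silyl ether 23 (not isolated)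
Conditions: 20 (5 equiv), toluene, 120 °C, sealed tube; then K2CO3 (0.1 equiv), MeOH, rt
Reagents that add atoms: none
Why: 17 is an electron-poor diene that its two benzyloxy groups polarise like a 1,3-dioxygenated butadiene: the benzyloxy-bearing terminus C2 (also the δ-carbon of the linear dienone and the oxocarbenium-like carbon of an enol ether) has the large LUMO coefficient, the aryl-bearing terminus C5 is the nucleophilic end, and 20 has its HOMO on the CH2 carbon. An asynchronous inverse-electron-demand [4+2] cycloaddition therefore bonds CH2 to C2 and the acetal carbon to C5 and closes ring B as the six-membered ring of bridged ketone 21 (suprafacial on both partners, two C–C bonds formed). Cheletropic extrusion of the carbonyl bridge from this norbornen-7-one, thermally allowed and driven by loss of a gas, gives cyclohexadiene 22; its only sp3 ring atoms are C(OSiMe3)2 and CH2, so 1,2-elimination of silanol can only aromatise to 23, and methanolysis frees 24. The closest known reaction type is the Diels–Alder reaction of tetrasubstituted cyclopentadienones with alkynes and electron-rich alkenes followed by loss of CO, together with the aromatising loss of alcohol from ketene-acetal adducts of 2-pyranones. The two bridgehead stereocentres of 21 form as a racemate, are locked to each other by the bicycle and vanish on CO loss, so nothing stereochemical has to be controlled. The step needs one regiochemistry (acetal carbon next to ring C; the reverse would give a catechol-type ring B) and chemoselectivity for cycloaddition over conjugate addition of the silyl ketene acetal at the vinylogous-ester carbon C4; the first is secured by the matched polarisation of the partners, the second by the two di-ortho-substituted aryl rings that flank C4. The same aryl groups should keep 17 from dimerising, as in tetraarylcyclopentadienones.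

Step 11
Reactants: 24 3,5-bis(benzyloxy)-4-(ArA)-2-(ArC)phenol
Product: 25 1,3,5-tris(benzyloxy)-2-(ArA)-4-(ArC)benzene
Conditions: BnBr (1.5 equiv), K2CO3 (2 equiv), DMF, 60 °C
Reagents that add atoms: benzyl bromide, BrCc1ccccc1
Why: Williamson etherification of a phenol with one free ortho position; after it the acetal-protected oxygen of ring A is the only oxygen that differs from the rest.

Step 12
Reactants: 25 1,3,5-tris(benzyloxy)-2-(ArA)-4-(ArC)benzene
Product: 26 3,5-bis(benzyloxy)-2-{2,4,6-tris(benzyloxy)-3-[2,4,6-tris(benzyloxy)phenyl]phenyl}phenol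
Conditions: conc. HCl (cat.), MeOH/THF 3:1, 50 °C
Reagents that add atoms: none
Why: Acid-catalysed acetal exchange removes the methoxymethyl group; the solvent methanol traps the methoxymethyl cation as the dimethyl acetal and keeps it from alkylating the electron-rich rings, and benzyl ethers are stable to dilute acid.

Step 13
Reactants: 26 3,5-bis(benzyloxy)-2-{2,4,6-tris(benzyloxy)-3-[2,4,6-tris(benzyloxy)phenyl]phenyl}phenol
Product: 27 trimethylammonium 3,5-bis(benzyloxy)-2-{2,4,6-tris(benzyloxy)-3-[2,4,6-tris(benzyloxy)phenyl]phenyl}phenyl sulfate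
Conditions: SO3·NMe3 (5 equiv), DMF, 60 °C
Reagents that add atoms: sulfur trioxide–trimethylamine complex, C[N+](C)(C)S(=O)(=O)[O-]
Why: O-sulfation of the single free phenol by SO3 transfer from the amine complex; the complex is too mild to sulfonate the rings, and the product is kept as its ammonium salt.

Step 14
Reactants: 27 trimethylammonium 3,5-bis(benzyloxy)-2-{2,4,6-tris(benzyloxy)-3-[2,4,6-tris(benzyloxy)phenyl]phenyl}phenyl sulfate
Product: 29 3,5-dihydroxy-2-[2,4,6-trihydroxy-3-(2,4,6-trihydroxyphenyl)phenyl]phenyl hydrogen sulfate, via trimethylammonium salt 28 (not isolated)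
Conditions: H2 (1 atm), 10% Pd/C, MeOH/THF, rt; filter; Dowex 50W (H+ form), 0 °C; freeze-dry
Reagents that add atoms: none
Why: Hydrogenolysis of eight benzyl aryl ethers under neutral conditions, to which an aryl sulfate salt is inert, followed by cold cation exchange to the hydrogen sulfate; the free acid should be handled cold and stored as a salt.

## Compound list

1 | 3,5-bis(benzyloxy)phenol | Oc1cc(OCc2ccccc2)cc(OCc2ccccc2)c1 | starting material
2 | oxalyl chloride | O=C(Cl)C(=O)Cl | starting material
3 | 3,5-bis(benzyloxy)phenyl chlorooxoacetate | O=C(Cl)C(=O)Oc1cc(OCc2ccccc2)cc(OCc2ccccc2)c1 | intermediate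
4 | 4,6-bis(benzyloxy)-1-benzofuran-2,3-dione | O=C1Oc2cc(OCc3ccccc3)cc(OCc3ccccc3)c2C1=O | intermediate
5 | sodium 3,5-bis(benzyloxy)-2-(methoxyoxalyl)phenolate | [Na+].[O-]c1cc(OCc2ccccc2)cc(OCc2ccccc2)c1C(=O)C(=O)OC | intermediate
6 | methyl 2-[2,4-bis(benzyloxy)-6-(methoxymethoxy)phenyl]-2-oxoacetate | COCOc1cc(OCc2ccccc2)cc(OCc2ccccc2)c1C(=O)C(=O)OC | intermediate
7 | 1,3,5-tris(benzyloxy)benzene | c1c(OCc2ccccc2)cc(OCc2ccccc2)cc1OCc1ccccc1 | starting material
8 | 2-bromo-1,3,5-tris(benzyloxy)benzene | Brc1c(OCc2ccccc2)cc(OCc2ccccc2)cc1OCc1ccccc1 | intermediate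
9 | 2-[(benzyloxy)methyl]oxirane (racemic) | C1OC1COCc1ccccc1 | starting material
10 | [2,4,6-tris(benzyloxy)phenyl]lithium | [Li]c1c(OCc2ccccc2)cc(OCc2ccccc2)cc1OCc1ccccc1 | intermediate
11 | 1-(benzyloxy)-3-[2,4,6-tris(benzyloxy)phenyl]propan-2-ol (racemic) | OC(COCc1ccccc1)Cc1c(OCc2ccccc2)cc(OCc2ccccc2)cc1OCc1ccccc1 | intermediate
12 | 1-(benzyloxy)-3-[2,4,6-tris(benzyloxy)phenyl]propan-2-one | O=C(COCc1ccccc1)Cc1c(OCc2ccccc2)cc(OCc2ccccc2)cc1OCc1ccccc1 | intermediate
13 | potassium 3-(benzyloxy)-1-[2,4,6-tris(benzyloxy)phenyl]prop-1-en-2-olate (enolate geometry not relevant) | [K+].[O-]C(COCc1ccccc1)=Cc1c(OCc2ccccc2)cc(OCc2ccccc2)cc1OCc1ccccc1 | intermediate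
14 | 5-(benzyloxy)-1-(ArA)-3-(ArC)pentane-1,2,4-trione (drawn as the triketone; expected to exist as the enol across C2–C3, so C3 is not a stable stereocentre) | O=C(COCc1ccccc1)C(c1c(OCc2ccccc2)cc(OCc2ccccc2)cc1OCc1ccccc1)C(=O)C(=O)c1c(OCOC)cc(OCc2ccccc2)cc1OCc1ccccc1 | intermediate
15 | (2E)-2,5-bis(benzyloxy)-1-(ArA)-3-(ArC)pent-2-ene-1,4-dione | O=C(COCc1ccccc1)/C(c1c(OCc2ccccc2)cc(OCc2ccccc2)cc1OCc1ccccc1)=C(OCc1ccccc1)\C(=O)c1c(OCOC)cc(OCc2ccccc2)cc1OCc1ccccc1 | intermediate
16 | 3,5-bis(benzyloxy)-4-hydroxy-4-(ArA)-2-(ArC)cyclopent-2-en-1-one (mixture of diastereomers, both dehydrate to 17) | O=C1C(OCc2ccccc2)C(O)(c2c(OCOC)cc(OCc3ccccc3)cc2OCc2ccccc2)C(OCc2ccccc2)=C1c1c(OCc2ccccc2)cc(OCc2ccccc2)cc1OCc1ccccc1 | intermediate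
17 | 2,4-bis(benzyloxy)-3-(ArA)-5-(ArC)cyclopenta-2,4-dien-1-one | O=C1C(OCc2ccccc2)=C(c2c(OCOC)cc(OCc3ccccc3)cc2OCc2ccccc2)C(OCc2ccccc2)=C1c1c(OCc2ccccc2)cc(OCc2ccccc2)cc1OCc1ccccc1 | intermediate
18 | trimethylsilyl acetate | CC(=O)O[Si](C)(C)C | starting material
19 | lithium 1-(trimethylsilyloxy)ethen-1-olate | [Li+].C=C([O-])O[Si](C)(C)C | intermediate
20 | 1,1-bis(trimethylsilyloxy)ethene | C=C(O[Si](C)(C)C)O[Si](C)(C)C | intermediate
21 | 1,3-bis(benzyloxy)-2-(ArA)-4-(ArC)-5,5-bis(trimethylsilyloxy)bicyclo[2.2.1]hept-2-en-7-one (racemic; the two bridgeheads are fixed relative to each other by the bicycle) | O=C1C2(OCc3ccccc3)CC(O[Si](C)(C)C)(O[Si](C)(C)C)C1(c1c(OCc3ccccc3)cc(OCc3ccccc3)cc1OCc1ccccc1)C(OCc1ccccc1)=C2c1c(OCOC)cc(OCc3ccccc3)cc1OCc1ccccc1 | intermediate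
22 | 1,3-bis(benzyloxy)-2-(ArA)-4-(ArC)-5,5-bis(trimethylsilyloxy)cyclohexa-1,3-diene | C[Si](C)(C)OC1(O[Si](C)(C)C)CC(OCc2ccccc2)=C(c2c(OCOC)cc(OCc3ccccc3)cc2OCc2ccccc2)C(OCc2ccccc2)=C1c1c(OCc2ccccc2)cc(OCc2ccccc2)cc1OCc1ccccc1 | intermediate
23 | [3,5-bis(benzyloxy)-4-(ArA)-2-(ArC)phenoxy]trimethylsilane | C[Si](C)(C)Oc1cc(OCc2ccccc2)c(-c2c(OCOC)cc(OCc3ccccc3)cc2OCc2ccccc2)c(OCc2ccccc2)c1-c1c(OCc2ccccc2)cc(OCc2ccccc2)cc1OCc1ccccc1 | intermediate
24 | 3,5-bis(benzyloxy)-4-(ArA)-2-(ArC)phenol | Oc1cc(OCc2ccccc2)c(-c2c(OCOC)cc(OCc3ccccc3)cc2OCc2ccccc2)c(OCc2ccccc2)c1-c1c(OCc2ccccc2)cc(OCc2ccccc2)cc1OCc1ccccc1 | intermediate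
25 | 1,3,5-tris(benzyloxy)-2-(ArA)-4-(ArC)benzene | c1ccccc1COc1cc(OCc2ccccc2)c(-c2c(OCOC)cc(OCc3ccccc3)cc2OCc2ccccc2)c(OCc2ccccc2)c1-c1c(OCc2ccccc2)cc(OCc2ccccc2)cc1OCc1ccccc1 | intermediate
26 | 3,5-bis(benzyloxy)-2-{2,4,6-tris(benzyloxy)-3-[2,4,6-tris(benzyloxy)phenyl]phenyl}phenol | Oc1cc(OCc2ccccc2)cc(OCc2ccccc2)c1-c1c(OCc2ccccc2)cc(OCc2ccccc2)c(-c2c(OCc3ccccc3)cc(OCc3ccccc3)cc2OCc2ccccc2)c1OCc1ccccc1 | intermediate
27 | trimethylammonium 3,5-bis(benzyloxy)-2-{2,4,6-tris(benzyloxy)-3-[2,4,6-tris(benzyloxy)phenyl]phenyl}phenyl sulfate | C[NH+](C)C.[O-]S(=O)(=O)Oc1cc(OCc2ccccc2)cc(OCc2ccccc2)c1-c1c(OCc2ccccc2)cc(OCc2ccccc2)c(-c2c(OCc3ccccc3)cc(OCc3ccccc3)cc2OCc2ccccc2)c1OCc1ccccc1 | intermediate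
28 | trimethylammonium 3,5-dihydroxy-2-[2,4,6-trihydroxy-3-(2,4,6-trihydroxyphenyl)phenyl]phenyl sulfate | C[NH+](C)C.[O-]S(=O)(=O)Oc1cc(O)cc(O)c1-c1c(O)cc(O)c(-c2c(O)cc(O)cc2O)c1O | intermediate
29 | 3,5-dihydroxy-2-[2,4,6-trihydroxy-3-(2,4,6-trihydroxyphenyl)phenyl]phenyl hydrogen sulfate | O=S(=O)(O)Oc1cc(O)cc(O)c1-c1c(O)cc(O)c(-c2c(O)cc(O)cc2O)c1O | target

## Step count and least certain steps

Total: 14 steps. Longest linear sequence: 11 steps (7 through steps 3, 4, 5, 6, 7, 8, 10, 11, 12, 13 and 14 to 29).

**Step 10 (key step).** The most likely failure is that no cycloadduct forms, because the new bond between the fully substituted acetal carbon and the terminus that carries ring C joins two crowded centres. Next most likely is that the silyl ketene acetal reacts as a plain nucleophile (conjugate addition at the vinylogous-ester carbon, or silyl transfer) or rearranges thermally by an O-to-C silyl shift before it adds. Incomplete extrusion of the carbonyl bridge is a lesser risk and would answer to more heat.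
Fallback (sets out from 7, 8 and 1, returns at 25): ring B is taken as a ready-made arene and the two aryl bonds are made by cross-coupling.
- 7 with two equivalents of N-bromosuccinimide gives 2,4-dibromo-1,3,5-tris(benzyloxy)benzene F1.
- Aryllithium 10, made from 8 as in step 4, is quenched with B(OMe)3 to give [2,4,6-tris(benzyloxy)phenyl]boronic acid F2.
- Suzuki–Miyaura coupling of F1 with one equivalent of F2 (Pd(OAc)2, SPhos, K3PO4, toluene, 100 °C) gives 1,3,5-tris(benzyloxy)-2-bromo-4-[2,4,6-tris(benzyloxy)phenyl]benzene F3.
- 1 is converted with MOMCl into 1,3-bis(benzyloxy)-5-(methoxymethoxy)benzene F4, which is lithiated next to the acetal group and borylated to [2,4-bis(benzyloxy)-6-(methoxymethoxy)phenyl]boronic acid F5.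
- A second coupling of F3 with F5 under the same conditions gives 25.
Both couplings are tetra-ortho-substituted and prone to protodeboronation, which is why this is the fallback and not the route.

**Step 7.** The enolate of 14 may be benzylated on the other oxygen (that of the benzyloxyacetyl ketone, which is less hindered) or on carbon. Ring closure of that isomer would give the dienone with both benzyloxy groups next to each other and aryl groups on both diene termini, which is useless for step 10.
Fallback (sets out from 8 and 6, returns at 17): the competing ketone is replaced by an ester, so that only one oxygen can be alkylated; this also removes the regioselective enolisation of step 6.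
- 8 is coupled with the Reformatsky reagent BrZnCH2CO2Me (Pd(dba)2, Q-Phos, THF) to give methyl [2,4,6-tris(benzyloxy)phenyl]acetate F6.
- The lithium enolate of F6 is acylated by 6 to give methyl 4-(ArA)-3,4-dioxo-2-(ArC)butanoate F7.
- O-benzylation of F7 (BnBr, Cs2CO3, DMF) gives methyl (2E)-3-(benzyloxy)-4-(ArA)-4-oxo-2-(ArC)but-2-enoate F8.
- Two equivalents of lithiated diethyl [(benzyloxy)methyl]phosphonate (CCOP(=O)(OCC)COCc1ccccc1) acylate at the ester to give diethyl [(3E)-1,4-bis(benzyloxy)-5-(ArA)-2,5-dioxo-3-(ArC)pent-3-en-1-yl]phosphonate F9.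
- The anion of F9 closes onto the aryl ketone by an intramolecular Horner–Wadsworth–Emmons reaction to give 17.

**Step 8.** Under alkoxide the vinylogous ester may be cleaved (loss of the enol ether benzyl group by addition–elimination, or retro-Claisen fragmentation). The shielded aryl ketone may also fail to accept the enolate, or the tertiary aldol may revert instead of dehydrating.
Fallback (sets out from 15, returns at 17): enolisation, addition and dehydration are separated.
- 15 is silylated at its only enolisable position (t-BuMe2SiOTf, Et3N, CH2Cl2, −78 °C) to give (2E)-2,5-bis(benzyloxy)-1-(ArA)-4-[(tert-butyldimethylsilyl)oxy]-3-(ArC)penta-2,4-dien-1-one F10.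
- Fluoride (Bu4NF, THF, −78 °C) releases the enolate from F10 without any alkoxide present and triggers the intramolecular aldol addition to 16.
- 16 is dehydrated with MsCl and Et3N to give 17.

**Step 14.** The sulfate monoester may be partly hydrolysed by the acidity that develops during a long hydrogenolysis of eight hindered benzyl ethers, or during the final proton exchange. The sulfate salt may also slow the catalyst so that debenzylation stops short.
Fallback (sets out from 26, returns at 29): the sulfate is carried as a neutral diester through debenzylation.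
- 26 is treated with 2,2,2-trichloroethyl chlorosulfate (Et3N, DMAP, THF) to give 3,5-bis(benzyloxy)-2-{2,4,6-tris(benzyloxy)-3-[2,4,6-tris(benzyloxy)phenyl]phenyl}phenyl 2,2,2-trichloroethyl sulfate F11.
- Transfer hydrogenolysis of F11 (Pd/C, HCO2NH4, MeOH) removes the benzyl ethers and the trichloroethyl group in a buffered medium and gives ammonium 3,5-dihydroxy-2-[2,4,6-trihydroxy-3-(2,4,6-trihydroxyphenyl)phenyl]phenyl sulfate F12.
- Cold cation exchange of F12 as in step 14 gives 29.

## Further compounds

F1 | step 10 | 2,4-dibromo-1,3,5-tris(benzyloxy)benzene | Brc1c(OCc2ccccc2)cc(OCc2ccccc2)c(Br)c1OCc1ccccc1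
F2 | step 10 | [2,4,6-tris(benzyloxy)phenyl]boronic acid | OB(O)c1c(OCc2ccccc2)cc(OCc2ccccc2)cc1OCc1ccccc1
F3 | step 10 | 1,3,5-tris(benzyloxy)-2-bromo-4-[2,4,6-tris(benzyloxy)phenyl]benzene | Brc1c(OCc2ccccc2)cc(OCc2ccccc2)c(-c2c(OCc3ccccc3)cc(OCc3ccccc3)cc2OCc2ccccc2)c1OCc1ccccc1
F4 | step 10 | 1,3-bis(benzyloxy)-5-(methoxymethoxy)benzene | COCOc1cc(OCc2ccccc2)cc(OCc2ccccc2)c1
F5 | step 10 | [2,4-bis(benzyloxy)-6-(methoxymethoxy)phenyl]boronic acid | COCOc1cc(OCc2ccccc2)cc(OCc2ccccc2)c1B(O)O
F6 | step 7 | methyl [2,4,6-tris(benzyloxy)phenyl]acetate | COC(=O)Cc1c(OCc2ccccc2)cc(OCc2ccccc2)cc1OCc1ccccc1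
F7 | step 7 | methyl 4-[2,4-bis(benzyloxy)-6-(methoxymethoxy)phenyl]-3,4-dioxo-2-[2,4,6-tris(benzyloxy)phenyl]butanoate | COC(=O)C(c1c(OCc2ccccc2)cc(OCc2ccccc2)cc1OCc1ccccc1)C(=O)C(=O)c1c(OCOC)cc(OCc2ccccc2)cc1OCc1ccccc1
F8 | step 7 | methyl (2E)-3-(benzyloxy)-4-[2,4-bis(benzyloxy)-6-(methoxymethoxy)phenyl]-4-oxo-2-[2,4,6-tris(benzyloxy)phenyl]but-2-enoate | COC(=O)/C(c1c(OCc2ccccc2)cc(OCc2ccccc2)cc1OCc1ccccc1)=C(OCc1ccccc1)\C(=O)c1c(OCOC)cc(OCc2ccccc2)cc1OCc1ccccc1
F9 | step 7 | diethyl {(3E)-1,4-bis(benzyloxy)-5-[2,4-bis(benzyloxy)-6-(methoxymethoxy)phenyl]-2,5-dioxo-3-[2,4,6-tris(benzyloxy)phenyl]pent-3-en-1-yl}phosphonate | CCOP(=O)(OCC)C(OCc1ccccc1)C(=O)/C(c1c(OCc2ccccc2)cc(OCc2ccccc2)cc1OCc1ccccc1)=C(OCc1ccccc1)\C(=O)c1c(OCOC)cc(OCc2ccccc2)cc1OCc1ccccc1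
F10 | step 8 | (2E)-2,5-bis(benzyloxy)-1-[2,4-bis(benzyloxy)-6-(methoxymethoxy)phenyl]-4-[(tert-butyldimethylsilyl)oxy]-3-[2,4,6-tris(benzyloxy)phenyl]penta-2,4-dien-1-one | CC(C)(C)[Si](C)(C)OC(=COCc1ccccc1)/C(c1c(OCc2ccccc2)cc(OCc2ccccc2)cc1OCc1ccccc1)=C(OCc1ccccc1)\C(=O)c1c(OCOC)cc(OCc2ccccc2)cc1OCc1ccccc1
F11 | step 14 | 3,5-bis(benzyloxy)-2-{2,4,6-tris(benzyloxy)-3-[2,4,6-tris(benzyloxy)phenyl]phenyl}phenyl 2,2,2-trichloroethyl sulfate | ClC(Cl)(Cl)COS(=O)(=O)Oc1cc(OCc2ccccc2)cc(OCc2ccccc2)c1-c1c(OCc2ccccc2)cc(OCc2ccccc2)c(-c2c(OCc3ccccc3)cc(OCc3ccccc3)cc2OCc2ccccc2)c1OCc1ccccc1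
F12 | step 14 | ammonium 3,5-dihydroxy-2-[2,4,6-trihydroxy-3-(2,4,6-trihydroxyphenyl)phenyl]phenyl sulfate | [NH4+].[O-]S(=O)(=O)Oc1cc(O)cc(O)c1-c1c(O)cc(O)c(-c2c(O)cc(O)cc2O)c1O
A1 | alternative 1 | 1,3,5-trimethoxybenzene | COc1cc(OC)cc(OC)c1
A2 | alternative 1 | 1,3,5-trimethoxy-2,4-bis(2,4,6-trimethoxyphenyl)benzene | COc1cc(OC)c(-c2c(OC)cc(OC)c(-c3c(OC)cc(OC)cc3OC)c2OC)c(OC)c1
A3 | alternative 1 | 2,4-bis(2,4,6-trihydroxyphenyl)benzene-1,3,5-triol | Oc1cc(O)c(-c2c(O)cc(O)c(-c3c(O)cc(O)cc3O)c2O)c(O)c1
A4 | alternative 2 | bis[3,5-bis(benzyloxy)phenyl] sulfate | O=S(=O)(Oc1cc(OCc2ccccc2)cc(OCc2ccccc2)c1)Oc1cc(OCc2ccccc2)cc(OCc2ccccc2)c1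
A5 | alternative 2 | 4,4',6,6'-tetrakis(benzyloxy)biphenyl-2,2'-diyl sulfate (cyclic) | O=S1(=O)Oc2cc(OCc3ccccc3)cc(OCc3ccccc3)c2-c2c(OCc3ccccc3)cc(OCc3ccccc3)cc2O1
A6 | alternative 3 | 3,5-bis(benzyloxy)-2-(trimethylsilyl)phenyl trifluoromethanesulfonate | C[Si](C)(C)c1c(OS(=O)(=O)C(F)(F)F)cc(OCc2ccccc2)cc1OCc1ccccc1
A7 | alternative 3 | caesium 2,4,6-tris(benzyloxy)benzenesulfonate | [Cs+].[O-]S(=O)(=O)c1c(OCc2ccccc2)cc(OCc2ccccc2)cc1OCc1ccccc1
A8 | alternative 3 | 2',4,4',6,6'-pentakis(benzyloxy)biphenyl-2-ol | Oc1cc(OCc2ccccc2)cc(OCc2ccccc2)c1-c1c(OCc2ccccc2)cc(OCc2ccccc2)cc1OCc1ccccc1
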